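Ring B (C5–C6–C7–C8–C9–C10, eudesmane numbering) with oxygen at C6 and isopropyl at C7 is the retron of a 2-silyloxy-3-isopropyl-diene cycloadduct, and its C5–C10 edge is shared with ring A. Both rings are therefore cut at once: bonds C5–C10 and C8–C9 arise in one intramolecular Diels–Alder reaction of an acyclic tetraene in which the cis-C3=C4 olefin of ring A is the tether, the C9=C10 isopropenyl unit the dienophile and the C5=C6(OSi)–C7=C8 silyl dienol ether the diene. The step closes rings A and B and sets quaternary C10 and C5; a temporary C2 silyloxy stereocentre, made by catalytic asymmetric methallylation, fixes the absolute sense and is deleted later.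

Key step: step 7

Remark (numbering): C1–C15 in the text are the eudesmane positions of the target (ring A = C1–C2–C3–C4–C5–C10, ring B = C5–C6–C7–C8–C9–C10, C14 = methyl on C10, C15 = methyl on C4, C11–C13 = isopropyl); beta is the face of the C14 methyl, alpha the opposite face.

Assumption: the BINOL–titanium methallylation of but-2-ynal follows the facial sense known for benzaldehyde ((R)-BINOL gives the (R)-carbinol; otherwise (S)-BINOL is used), and 1 and 10 are taken as catalogue compounds.

Step 1
Reactants: 1 but-2-ynal; 2 tributyl(2-methylprop-2-en-1-yl)stannane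
Product: 3 (4R)-2-methylhept-1-en-5-yn-4-ol
Conditions: (R)-BINOL (10 mol %), Ti(OiPr)4 (10 mol %), 4 Å MS, CH2Cl2, −20 °C; aq NaHCO3
Reagents that add atoms: none
Why: Keck catalytic asymmetric methallylation, in which the chiral BINOL–titanium Lewis acid activates the aldehyde and exposes one carbonyl face to the allylstannane, should set the (R)-carbinol centre that becomes C2.

Step 2
Reactants: 3 (4R)-2-methylhept-1-en-5-yn-4-ol
Product: 5 (4R,5Z)-6-iodo-2-methylhepta-1,5-dien-4-ol, via cyclic vinylalanate 4 (not isolated)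
Conditions: NaAlH2(OCH2CH2OMe)2, THF, 0 °C to rt; then I2, −78 °C
Reagents that add atoms: iodine, II
Why: Alkoxide-directed trans-hydroalumination of the propargylic alcohol places aluminium on the distal alkyne carbon inside a five-membered ring and iodinolysis goes with retention, so the carbinol carbon and iodine should end cis (Z), the geometry that later holds C2 and C5 cis on C3=C4.

Step 3
Reactants: 5 (4R,5Z)-6-iodo-2-methylhepta-1,5-dien-4-ol
Product: 6 tert-butyl{[(4R,5Z)-6-iodo-2-methylhepta-1,5-dien-4-yl]oxy}dimethylsilane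
Conditions: TBSCl, imidazole, DMF, rt
Reagents that add atoms: tert-butyldimethylsilyl chloride, CC(C)(C)[Si](C)(C)Cl
Why: Imidazole-promoted silylation of a secondary alcohol gives the bulky silyl ether that survives the organometallic steps and later controls the diene face.

Step 4
Reactants: 6 tert-butyl{[(4R,5Z)-6-iodo-2-methylhepta-1,5-dien-4-yl]oxy}dimethylsilane; 7 2-bromo-N-methoxy-N-methylacetamide
Product: 9 (3Z,5R)-5-[(tert-butyldimethylsilyl)oxy]-N-methoxy-N,3,7-trimethylocta-3,7-dienamide, via zinc amide enolate 8 (not isolated)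
Conditions: 7, Zn dust (TMSCl-activated), THF, rt; then 6, Pd2(dba)3 (2.5 mol %), XPhos (10 mol %), THF, 50 °C
Reagents that add atoms: none
Why: Negishi coupling of a Reformatsky-type zinc reagent with an alkenyl iodide proceeds with retention of olefin geometry and installs C5 and C6 without a free basic enolate that could move the skipped double bond into conjugation.

Step 5
Reactants: 9 (3Z,5R)-5-[(tert-butyldimethylsilyl)oxy]-N-methoxy-N,3,7-trimethylocta-3,7-dienamide; 10 2-bromo-3-methylbut-1-ene
Product: 12 (5Z,7R)-7-[(tert-butyldimethylsilyl)oxy]-5,9-dimethyl-2-(propan-2-yl)deca-1,5,9-trien-3-one, via alkenylmagnesium bromide 11 (not isolated)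
Conditions: 10, Mg, THF; then 9, THF, −40 to 0 °C; cold aq NH4Cl
Reagents that add atoms: none
Why: Weinreb ketone synthesis, in which the chelated tetrahedral intermediate stops at mono-addition, should release the cross-conjugated enone carrying C7 and C8 on work-up.

Step 6
Reactants: 12 (5Z,7R)-7-[(tert-butyldimethylsilyl)oxy]-5,9-dimethyl-2-(propan-2-yl)deca-1,5,9-trien-3-one
Product: 13 (3Z,5Z,7R)-3,7-bis[(tert-butyldimethylsilyl)oxy]-5,9-dimethyl-2-(propan-2-yl)deca-1,3,5,9-tetraene
Conditions: TBSOTf (1.1 equiv), Et3N (2 equiv), CH2Cl2, −78 °C; aq NaHCO3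
Reagents that add atoms: tert-butyldimethylsilyl trifluoromethanesulfonate, CC(C)(C)[Si](C)(C)OS(=O)(=O)C(F)(F)F
Why: Soft enolisation (silyl triflate and amine) removes the doubly activated C5 proton, the only enolisable site, and should give the (Z)-silyl dienol ether with C4 cis to oxygen, that is, on the outside of the future s-cis diene.

Step 7
Reactants: 13 (3Z,5Z,7R)-3,7-bis[(tert-butyldimethylsilyl)oxy]-5,9-dimethyl-2-(propan-2-yl)deca-1,3,5,9-tetraene
Product: 14 (4aS,6R,8aR)-1,6-bis[(tert-butyldimethylsilyl)oxy]-4a,8-dimethyl-2-(propan-2-yl)-3,4,4a,5,6,8a-hexahydronaphthalene (2-alpha,6-bis(silyloxy)eudesma-3,6-diene, 5-alpha-H, 10-beta-methyl)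
Conditions: toluene (5 mM), Et3N (0.5 equiv), BHT (cat.), base-washed sealed tube, 190 °C
Reagents that add atoms: none
Why: Thermal type 1 intramolecular Diels–Alder reaction (concerted, asynchronous [4+2]) of the 2-silyloxy diene C5=C6–C7=C8 with the unactivated 1,1-disubstituted alkene C9=C10, the closest known type being the thermal cyclisation of silyl dienol ether 1,7,9-decatrienes to decalins. Ring B closes as the cycloadduct ring through C5–C10 and C8–C9, and ring A closes in the same event as the tether ring through C5–C10, its (Z)-C3=C4 olefin holding C2 and C5 cis so that the four-atom tether can reach across. The trans ring fusion (H5 anti to the C14 methyl) is expected from the transition state with the tether exo and the C14 methyl under the diene, in which ring A is a half-chair and C6 and C9 are both pseudo-equatorial on it. The absolute sense at C5 and C10 is set by the C2 stereocentre: its silyloxy group stays pseudo-equatorial (alpha), because addition to the other diene face would force it 1,3-diaxial to the C14 methyl on C10. The step needs the (Z)-enol ether geometry of 13, which keeps the tether on the outside of the s-cis diene and excludes 6-pi electrocyclisation, and it needs the cycloaddition to outrun the [1,5]-hydrogen shift from C2 to C6, which high dilution, base-washed glass and the lowest workable temperature should favour.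

Step 8
Reactants: 14 (4aS,6R,8aR)-1,6-bis[(tert-butyldimethylsilyl)oxy]-4a,8-dimethyl-2-(propan-2-yl)-3,4,4a,5,6,8a-hexahydronaphthalene
Product: 16 (2S,4aS,6R,8aR)-6-hydroxy-4a,8-dimethyl-2-(propan-2-yl)-3,4,4a,5,6,8a-hexahydronaphthalen-1(2H)-one (2-alpha-hydroxyeudesm-3-en-6-one), via C2-silyloxy ketone 15 (not isolated)
Conditions: HF·pyridine, pyridine, THF, 0 °C to rt
Reagents that add atoms: none
Why: Fluoride-mediated desilylation cleaves the enol ether first and the allylic ether second, and the liberated enol should be protonated at C7 on the axial alpha face (anti to the C14 methyl), giving the equatorial beta isopropyl group, which is also the thermodynamic epimer.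

Step 9
Reactants: 16 (2S,4aS,6R,8aR)-6-hydroxy-4a,8-dimethyl-2-(propan-2-yl)-3,4,4a,5,6,8a-hexahydronaphthalen-1(2H)-one
Product: 17 (1R,2S,4aS,6R,8aR)-4a,8-dimethyl-2-(propan-2-yl)-1,2,3,4,4a,5,6,8a-octahydronaphthalene-1,6-diol (eudesm-3-ene-2-alpha,6-beta-diol)
Conditions: LiBH(s-Bu)3 (2.5 equiv), THF, −78 °C; aq NH4Cl
Reagents that add atoms: none
Why: Bulky trialkylborohydride reduction, in which hydride approaches C6 along the equatorial trajectory from the alpha face because the beta face is shielded by the 1,3-diaxial C14 methyl, should give the axial 6-beta alcohol.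

Step 10
Reactants: 17 (1R,2S,4aS,6R,8aR)-4a,8-dimethyl-2-(propan-2-yl)-1,2,3,4,4a,5,6,8a-octahydronaphthalene-1,6-diol
Product: 18 (1R,2S,4aR,8aR)-4a,8-dimethyl-2-(propan-2-yl)-1,2,3,4,4a,5,6,8a-octahydronaphthalen-1-ol (eudesm-3-en-6-beta-ol)
Conditions: Et3SiH (5 equiv), BF3·OEt2 (2 equiv), CH2Cl2, −78 to −30 °C
Reagents that add atoms: none
Why: Ionic hydrogenation, in which BF3 ionises only the allylic C2 hydroxyl and the silane delivers hydride to the less substituted terminus (C2) of the C2–C3–C4 allyl cation, should delete the temporary stereocentre and leave the trisubstituted C3=C4 olefin.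

Step 11
Reactants: 18 (1R,2S,4aR,8aR)-4a,8-dimethyl-2-(propan-2-yl)-1,2,3,4,4a,5,6,8a-octahydronaphthalen-1-ol; 19 (2E)-3-[4-(acetyloxy)phenyl]prop-2-enoic acid
Product: 21 (1R,2S,4aR,8aR)-4a,8-dimethyl-2-(propan-2-yl)-1,2,3,4,4a,5,6,8a-octahydronaphthalen-1-yl (2E)-3-[4-(acetyloxy)phenyl]prop-2-enoate, via acid chloride 20 (not isolated)
Conditions: 19, (COCl)2, DMF (cat.), CH2Cl2, rt, evaporate; then 18, DMAP, Et3N, CH2Cl2, 40 °C
Reagents that add atoms: none
Why: Acylation of the hindered axial alcohol by an acid chloride under DMAP nucleophilic catalysis (acylpyridinium ion) touches no stereocentre and keeps the E olefin of the cinnamate.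

Step 12
Reactants: 21 (1R,2S,4aR,8aR)-4a,8-dimethyl-2-(propan-2-yl)-1,2,3,4,4a,5,6,8a-octahydronaphthalen-1-yl (2E)-3-[4-(acetyloxy)phenyl]prop-2-enoate
Product: 22 (1R,2S,4aR,8aR)-4a,8-dimethyl-2-(propan-2-yl)-1,2,3,4,4a,5,6,8a-octahydronaphthalen-1-yl (2E)-3-(4-hydroxyphenyl)prop-2-enoate (CNP0220414.1)
Conditions: K2CO3 (0.2 equiv), MeOH, 0 °C; aq NH4Cl
Reagents that add atoms: none
Why: Base-catalysed transesterification should cleave the aryl acetate (phenoxide leaving group) far faster than the hindered secondary alkyl cinnamate.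

Compound list
1 | but-2-ynal | CC#CC=O | starting material
2 | tributyl(2-methylprop-2-en-1-yl)stannane | C=C(C)C[Sn](CCCC)(CCCC)CCCC | starting material
3 | (4R)-2-methylhept-1-en-5-yn-4-ol | C=C(C)C[C@@H](O)C#CC | intermediate
4 | sodium cyclic vinylalanate: five-membered O–Al–C(CH3)=CH–CH ring, Al carrying two 2-methoxyethoxy groups, ring CH carrying the 2-methylallyl group with the configuration of 3 | [Na+].C=C(C)C[C@@H]1C=C(C)[Al-](OCCOC)(OCCOC)O1 | intermediate
5 | (4R,5Z)-6-iodo-2-methylhepta-1,5-dien-4-ol | C=C(C)C[C@@H](O)/C=C(\I)C | intermediate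
6 | tert-butyl{[(4R,5Z)-6-iodo-2-methylhepta-1,5-dien-4-yl]oxy}dimethylsilane | C=C(C)C[C@@H](O[Si](C)(C)C(C)(C)C)/C=C(\I)C | intermediate
7 | 2-bromo-N-methoxy-N-methylacetamide | CON(C)C(=O)CBr | starting material
8 | bromo{2-[methoxy(methyl)amino]-2-oxoethyl}zinc | CON(C)C(=O)C[Zn]Br | intermediate
9 | (3Z,5R)-5-[(tert-butyldimethylsilyl)oxy]-N-methoxy-N,3,7-trimethylocta-3,7-dienamide | C=C(C)C[C@@H](O[Si](C)(C)C(C)(C)C)/C=C(\CC(=O)N(C)OC)C | intermediate
10 | 2-bromo-3-methylbut-1-ene | C=C(Br)C(C)C | starting material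
11 | bromo(3-methylbut-1-en-2-yl)magnesium | C=C([Mg]Br)C(C)C | intermediate
12 | (5Z,7R)-7-[(tert-butyldimethylsilyl)oxy]-5,9-dimethyl-2-(propan-2-yl)deca-1,5,9-trien-3-one | C=C(C)C[C@@H](O[Si](C)(C)C(C)(C)C)/C=C(\CC(=O)C(=C)C(C)C)C | intermediate
13 | (3Z,5Z,7R)-3,7-bis[(tert-butyldimethylsilyl)oxy]-5,9-dimethyl-2-(propan-2-yl)deca-1,3,5,9-tetraene | C=C(C)C[C@@H](O[Si](C)(C)C(C)(C)C)/C=C(/C)\C=C(/O[Si](C)(C)C(C)(C)C)C(=C)C(C)C | intermediate
14 | (4aS,6R,8aR)-1,6-bis[(tert-butyldimethylsilyl)oxy]-4a,8-dimethyl-2-(propan-2-yl)-3,4,4a,5,6,8a-hexahydronaphthalene | CC1=C[C@H](O[Si](C)(C)C(C)(C)C)C[C@]2(C)CCC(C(C)C)=C(O[Si](C)(C)C(C)(C)C)[C@@H]12 | intermediate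
15 | (2S,4aS,6R,8aR)-6-[(tert-butyldimethylsilyl)oxy]-4a,8-dimethyl-2-(propan-2-yl)-3,4,4a,5,6,8a-hexahydronaphthalen-1(2H)-one | CC1=C[C@H](O[Si](C)(C)C(C)(C)C)C[C@]2(C)CC[C@@H](C(C)C)C(=O)[C@@H]12 | intermediate
16 | (2S,4aS,6R,8aR)-6-hydroxy-4a,8-dimethyl-2-(propan-2-yl)-3,4,4a,5,6,8a-hexahydronaphthalen-1(2H)-one | CC1=C[C@H](O)C[C@]2(C)CC[C@@H](C(C)C)C(=O)[C@@H]12 | intermediate
17 | (1R,2S,4aS,6R,8aR)-4a,8-dimethyl-2-(propan-2-yl)-1,2,3,4,4a,5,6,8a-octahydronaphthalene-1,6-diol | CC1=C[C@H](O)C[C@]2(C)CC[C@@H](C(C)C)[C@@H](O)[C@@H]12 | intermediate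
18 | (1R,2S,4aR,8aR)-4a,8-dimethyl-2-(propan-2-yl)-1,2,3,4,4a,5,6,8a-octahydronaphthalen-1-ol | CC1=CCC[C@]2(C)CC[C@@H](C(C)C)[C@@H](O)[C@@H]12 | intermediate
19 | (2E)-3-[4-(acetyloxy)phenyl]prop-2-enoic acid | CC(=O)Oc1ccc(/C=C/C(=O)O)cc1 | starting material
20 | (2E)-3-[4-(acetyloxy)phenyl]prop-2-enoyl chloride | CC(=O)Oc1ccc(/C=C/C(=O)Cl)cc1 | intermediate
21 | (1R,2S,4aR,8aR)-4a,8-dimethyl-2-(propan-2-yl)-1,2,3,4,4a,5,6,8a-octahydronaphthalen-1-yl (2E)-3-[4-(acetyloxy)phenyl]prop-2-enoate | CC1=CCC[C@]2(C)CC[C@@H](C(C)C)[C@@H](OC(=O)/C=C/c3ccc(OC(C)=O)cc3)[C@@H]12 | intermediate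
22 | (1R,2S,4aR,8aR)-4a,8-dimethyl-2-(propan-2-yl)-1,2,3,4,4a,5,6,8a-octahydronaphthalen-1-yl (2E)-3-(4-hydroxyphenyl)prop-2-enoate | CC1=CCC[C@]2(C)CC[C@@H](C(C)C)[C@@H](OC(=O)/C=C/c3ccc(O)cc3)[C@@H]12 | target

Total step count: 12. Longest linear sequence: 12 steps (1 to 22).

Steps most likely to fail

Step 7. The cycloaddition may lose to thermal [1,5]-hydrogen migration from C2 to C6 through the cis-diene, or may discriminate poorly between the exo- and endo-tether transition states (cis ring fusion) or between the two diene faces. Fallback: the same two bonds would be closed by a metal-templated pathway instead of a pericyclic one. A cationic rhodium catalyst made from [Rh(cod)Cl]2, AgSbF6 and P[OCH(CF3)2]3 in THF at 55 °C would be used; this is the intramolecular diene–alkene [4+2] of trienes without activating groups, which runs through oxidative cyclisation to a rhodacycle and reductive elimination, far below the temperature of sigmatropic shifts. It sets out from 13 and comes back at 14, and it makes no new compound (F0).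

Step 10. The allyl cation may lose a proton to give dienes, or may take hydride at C4 so that the olefin moves to C2=C3. Fallback: a radical instead of a cationic deoxygenation, setting out from 17. CBr4 and PPh3 in CH2Cl2 at 0 °C should convert only the allylic hydroxyl (the axial C6 hydroxyl is too hindered) into the allylic bromide (1R,2S,4aS,8aR)-6-bromo-4a,8-dimethyl-2-(propan-2-yl)-1,2,3,4,4a,5,6,8a-octahydronaphthalen-1-ol F3; either C2 epimer or the allylic isomer is acceptable, since all give the same allyl radical. Bu3SnH and AIBN in benzene at 80 °C would then reduce it through the C2–C3–C4 allyl radical, which should take hydrogen at the less hindered C2, and the sequence comes back at 18.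

Step 5. The Grignard reagent may deprotonate the acidic C5 methylene instead of adding, with migration of the C3=C4 double bond into conjugation. Fallback: a non-basic carbonyl addition, setting out from 9. i-Bu2AlH in THF at −78 °C would give the aldehyde (3Z,5R)-5-[(tert-butyldimethylsilyl)oxy]-3,7-dimethylocta-3,7-dienal F1. Nozaki–Hiyama–Kishi coupling with 10 (CrCl2, NiCl2 cat., DMF, rt) would give the allylic alcohol (5Z,7R)-7-[(tert-butyldimethylsilyl)oxy]-5,9-dimethyl-2-(propan-2-yl)deca-1,5,9-trien-3-ol F2 as both carbinol epimers. Dess–Martin periodinane with NaHCO3 in CH2Cl2 would then oxidise it, and the sequence comes back at 12.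

Further compounds
F0 | step 7 | none | none
F1 | step 5 | (3Z,5R)-5-[(tert-butyldimethylsilyl)oxy]-3,7-dimethylocta-3,7-dienal | C=C(C)C[C@@H](O[Si](C)(C)C(C)(C)C)/C=C(\CC=O)C
F2 | step 5 | (5Z,7R)-7-[(tert-butyldimethylsilyl)oxy]-5,9-dimethyl-2-(propan-2-yl)deca-1,5,9-trien-3-ol (both C3 epimers) | C=C(C)C[C@@H](O[Si](C)(C)C(C)(C)C)/C=C(\CC(O)C(=C)C(C)C)C
F3 | step 10 | (1R,2S,4aS,8aR)-6-bromo-4a,8-dimethyl-2-(propan-2-yl)-1,2,3,4,4a,5,6,8a-octahydronaphthalen-1-ol (either C6 epimer) | CC1=CC(Br)C[C@]2(C)CC[C@@H](C(C)C)[C@@H](O)[C@@H]12
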